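The cyclohexane ring (C5–C10) hides a four-carbon chain, C9–C10(C14)–C5–C6, that is an α-methyl-β-alkenyl succinaldehydic acid. It is cut out of the ring at C6–C7 and C8–C9 and traced back to a chiral 5-alkoxybutenolide whose carbonyl, α, β and acetal carbons become C9, C10, C5 and C6. One three-component operation adds an isopropenyl copper reagent to the β-carbon anti to the menthyloxy group and methylates the enolate, forming C5–C4 and C10–C14 and fixing C5 absolutely. The precursor is (5S)-5-(d-menthyloxy)furan-2(5H)-one. The ring is later closed on a butenolide that supplies C7, C8 and the lactone carbons C11–C13.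

Key step: step 3

Remark: atoms carry the elemane numbering of the target (ring C5–C10; C1=C2 vinyl and C14 methyl on C10; C4(=C3)–C15 on C5; lactone C8–O–C12(=O)–C11(C13)–C7). With C14 drawn up (β) the target is 5β-side chain, 6β-O, 7αH, 8αH, 9α-OH, C13 on the H7 face, i.e. (5R,6S,7S,8S,9S,10S,11R). The supplied structures of the butenolide precursor and of the key-step product were checked against the target and need no correction.

Step 1
Reactants: 1 furfural
Product: 3 racemic 5-hydroxyfuran-2(5H)-one, via furfural endoperoxide 2 (not isolated)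
Conditions: O2, visible light, rose bengal (disodium salt, C20H2Cl4I4Na2O5, catalytic), MeOH, 20 °C
Reagents that add atoms: oxygen, O=O
Why: Sensitised singlet-oxygen [4+2] cycloaddition to the furan gives endoperoxide 2, and methanol then attacks its formyl group so that methyl formate leaves and the hydroxybutenolide remains (photooxygenation of a 2-furaldehyde), the lactol centre being formed racemic and fixed only in step 2.

Step 2
Reactants: 3 racemic 5-hydroxyfuran-2(5H)-one; 4 (+)-menthol
Product: 6 (5S)-5-[(1S,2R,5S)-menthyloxy]furan-2(5H)-one, via 5R acetal epimer 5 (not isolated)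
Conditions: p-toluenesulfonic acid monohydrate (catalytic), toluene, reflux, Dean–Stark; crystallisation from petroleum ether, −20 °C; mother liquor re-equilibrated with the same acid and recrystallised
Reagents that add atoms: (+)-menthol, C[C@H]1CC[C@@H]([C@H](C1)O)C(C)C
Why: Acid-catalysed acetalisation of the lactol with the chiral alcohol gives both C5 epimers, of which the (5S) epimer, being the mirror image of the known crystalline acetal of (−)-menthol, should crystallise, while the acid keeps the acetal centre of the soluble epimer 5 equilibrating so that it is drawn over into 6.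

Step 3
Reactants: 6 (5S)-5-[(1S,2R,5S)-menthyloxy]furan-2(5H)-one; 7 isopropenylmagnesium bromide; 8 iodomethane
Product: 10 (3S,4R,5S)-3-methyl-5-[(1S,2R,5S)-menthyloxy]-4-(prop-1-en-2-yl)dihydrofuran-2(3H)-one (3,4-trans-4,5-trans), via bromomagnesium enolate 9 (not isolated)
Conditions: 7 (2.2 equiv), CuBr·SMe2 (1.1 equiv), THF–Me2S, −40 °C; then 6, −78 °C; then MeI (5 equiv), DMPU, −78 → −20 °C; aq NH4Cl
Reagents that add atoms: isopropenylmagnesium bromide, C=C(C)[Mg]Br; iodomethane, CI
Why: The diisopropenylcuprate made in the flask from 7 and CuBr·SMe2 (monovalent copper) forms a π-complex with the enoate, adds oxidatively at the β-carbon to a trivalent-copper β-adduct and reductively eliminates, which makes C5–C4 and leaves bromomagnesium enolate 9, and iodomethane then alkylates 9 at carbon to make C10–C14. The closest known reaction type is the tandem conjugate addition–enolate alkylation of 5-alkoxyfuran-2(5H)-ones, which is the three-component cuprate addition–alkylation long used on butenolides and cycloalkenones. No ring is closed. The new C5 centre is controlled by the acetal carbon (future C6): its menthyloxy group covers one face of the flat butenolide, the copper reagent attacks the other, and since the acetal is the single (5S) epimer this sets C5 in the absolute sense of the target. The new C10 centre is controlled by C5, the electrophile entering trans to the isopropenyl group, but only its constitution matters because step 4 re-enolises it. The step needs 1,4- and not 1,2-addition, which the soft copper reagent at −78 °C secures, and clean mono-C-methylation, which DMPU, excess iodomethane and a cold quench are chosen to secure.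

Step 4
Reactants: 10 (3S,4R,5S)-3-methyl-5-[(1S,2R,5S)-menthyloxy]-4-(prop-1-en-2-yl)dihydrofuran-2(3H)-one; 11 acetaldehyde
Product: 13 (3R,4S,5S)-3-(1-hydroxyethyl)-3-methyl-5-[(1S,2R,5S)-menthyloxy]-4-(prop-1-en-2-yl)dihydrofuran-2(3H)-one (both carbinol epimers), via lithium enolate 12 (not isolated)
Conditions: LDA (commercial solution, 1.2 equiv), THF, −78 °C; CH3CHO (3 equiv), −78 °C; AcOH, −78 °C
Reagents that add atoms: acetaldehyde, CC=O
Why: Aldol addition of the tetrasubstituted lithium lactone enolate 12 to acetaldehyde creates quaternary C10, the aldehyde approaching the enolate face anti to the neighbouring C5 isopropenyl group so that the two-carbon unit ends trans and the C14 methyl cis to the C5 side chain, while the carbinol centre, formed as a mixture, disappears in step 5 and the cold acetic acid quench prevents retro-aldol cleavage.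

Step 5
Reactants: 13 (3R,4S,5S)-3-(1-hydroxyethyl)-3-methyl-5-[(1S,2R,5S)-menthyloxy]-4-(prop-1-en-2-yl)dihydrofuran-2(3H)-one
Product: 14 (3S,4S,5S)-3-ethenyl-3-methyl-5-[(1S,2R,5S)-menthyloxy]-4-(prop-1-en-2-yl)dihydrofuran-2(3H)-one
Conditions: Burgess reagent (methyl N-(triethylammoniosulfonyl)carbamate, 2 equiv), toluene, 70 °C
Reagents that add atoms: none
Why: Burgess dehydration proceeds through the sulfamate ester and a thermal syn-elimination, and because the only β-hydrogens are those of the carbinol methyl group (the other neighbour is quaternary C10) both epimers converge on the C1=C2 vinyl group under neutral conditions that spare the acetal.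

Step 6
Reactants: 14 (3S,4S,5S)-3-ethenyl-3-methyl-5-[(1S,2R,5S)-menthyloxy]-4-(prop-1-en-2-yl)dihydrofuran-2(3H)-one
Product: 15 (2S,3S)-2-ethenyl-2-methyl-3-(prop-1-en-2-yl)butane-1,4-diol
Conditions: LiAlH4, THF, 0 → 20 °C; Fieser work-up
Reagents that add atoms: none
Why: Hydride reduction of the lactone carbonyl opens the ring to a hemiacetal that sheds menthoxide and is reduced further, so that C9 and C6 both become primary alcohols, the auxiliary is released as (+)-menthol for recovery and the C5 and C10 centres are untouched, the transient C6 aldehyde being reduced faster than it can enolise.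

Step 7
Reactants: 15 (2S,3S)-2-ethenyl-2-methyl-3-(prop-1-en-2-yl)butane-1,4-diol
Product: 16 (2S,3S)-4-[(tert-butyldimethylsilyl)oxy]-2-ethenyl-2-methyl-3-(prop-1-en-2-yl)butan-1-ol (C6–O silylated)
Conditions: TBSCl (1.05 equiv), imidazole, CH2Cl2, −20 °C
Reagents that add atoms: tert-butyldimethylsilyl chloride, CC(C)(C)[Si](C)(C)Cl
Why: Sterically controlled monosilylation should take the C6 hydroxyl, which sits on a methylene next to a tertiary carbon, ahead of the neopentylic C9 hydroxyl next to quaternary C10 when a slight excess of the bulky silyl chloride is used at low temperature.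

Step 8
Reactants: 16 (2S,3S)-4-[(tert-butyldimethylsilyl)oxy]-2-ethenyl-2-methyl-3-(prop-1-en-2-yl)butan-1-ol
Product: 17 (2S,3S)-4-[(tert-butyldimethylsilyl)oxy]-2-ethenyl-2-methyl-3-(prop-1-en-2-yl)butanal (C9 aldehyde)
Conditions: Dess–Martin periodinane, CH2Cl2, 0 → 20 °C
Reagents that add atoms: none
Why: Dess–Martin oxidation of the primary alcohol gives the C9 aldehyde, which has no α-hydrogen and so can neither enolise nor epimerise.

Step 9
Reactants: 18 3-methylfuran-2(5H)-one
Product: 19 tert-butyldimethyl[(3-methylfuran-2-yl)oxy]silane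
Conditions: TBSOTf, Et3N, CH2Cl2, 0 °C
Reagents that add atoms: tert-butyldimethylsilyl trifluoromethanesulfonate, CC(C)(C)[Si](C)(C)OS(=O)(=O)C(F)(F)F
Why: Soft enolisation of the butenolide with the silyl triflate and triethylamine and O-silylation of the dienolate give the aromatic 2-silyloxyfuran, the usual nucleophile for vinylogous Mukaiyama aldol reactions.

Step 10
Reactants: 17 (2S,3S)-4-[(tert-butyldimethylsilyl)oxy]-2-ethenyl-2-methyl-3-(prop-1-en-2-yl)butanal; 19 tert-butyldimethyl[(3-methylfuran-2-yl)oxy]silane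
Product: 20 (5S)-5-[(1S,2S,3S)-4-[(tert-butyldimethylsilyl)oxy]-2-ethenyl-1-hydroxy-2-methyl-3-(prop-1-en-2-yl)butyl]-3-methylfuran-2(5H)-one (8S,9S adduct)
Conditions: BF3·OEt2 (1.1 equiv), CH2Cl2, −78 °C; aq NaHCO3
Reagents that add atoms: tert-butyldimethyl[(3-methylfuran-2-yl)oxy]silane, Cc1ccoc1O[Si](C)(C)C(C)(C)C
Why: Vinylogous Mukaiyama aldol reaction in which the silyloxyfuran attacks the BF3-activated aldehyde through C5 of the furan and so forms C8–C9; the open transition state of the Lewis acid variant favours the threo arrangement of lactone oxygen and carbinol that becomes the trans C8–O/C9–OH relation of the ring, and the aldehyde face should follow Felkin–Anh control at quaternary C10, the nucleophile coming anti to the bulky C5 branch and past the flat vinyl group instead of the methyl group, so that the (8S,9S) adduct is expected as the main isomer and is separated from its diastereomers.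

Step 11
Reactants: 20 (5S)-5-[(1S,2S,3S)-4-[(tert-butyldimethylsilyl)oxy]-2-ethenyl-1-hydroxy-2-methyl-3-(prop-1-en-2-yl)butyl]-3-methylfuran-2(5H)-one
Product: 21 (5S)-5-[(1S,2S,3S)-1,4-bis[(tert-butyldimethylsilyl)oxy]-2-ethenyl-2-methyl-3-(prop-1-en-2-yl)butyl]-3-methylfuran-2(5H)-one
Conditions: TBSOTf (1.3 equiv), 2,6-lutidine, CH2Cl2, −78 → 0 °C
Reagents that add atoms: tert-butyldimethylsilyl trifluoromethanesulfonate, CC(C)(C)[Si](C)(C)OS(=O)(=O)C(F)(F)F
Why: Silylation of the hindered C9 hydroxyl with the silyl triflate uses 2,6-lutidine, a base too weak at low temperature to convert the butenolide into its silyloxyfuran, so the C8 centre should be kept.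

Step 12
Reactants: 21 (5S)-5-[(1S,2S,3S)-1,4-bis[(tert-butyldimethylsilyl)oxy]-2-ethenyl-2-methyl-3-(prop-1-en-2-yl)butyl]-3-methylfuran-2(5H)-one
Product: 22 (5S)-5-[(1S,2S,3S)-1-[(tert-butyldimethylsilyl)oxy]-2-ethenyl-4-hydroxy-2-methyl-3-(prop-1-en-2-yl)butyl]-3-methylfuran-2(5H)-one (C6–OH free)
Conditions: HF·pyridine, pyridine, THF, 0 °C
Reagents that add atoms: none
Why: Pyridine-buffered HF·pyridine cleaves the unhindered primary silyl ether at C6 much faster than the secondary one at C9 that is flanked by quaternary C10, a standard primary-over-secondary desilylation.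

Step 13
Reactants: 22 (5S)-5-[(1S,2S,3S)-1-[(tert-butyldimethylsilyl)oxy]-2-ethenyl-4-hydroxy-2-methyl-3-(prop-1-en-2-yl)butyl]-3-methylfuran-2(5H)-one
Product: 23 (2S,3S,4S)-4-[(tert-butyldimethylsilyl)oxy]-3-ethenyl-3-methyl-4-[(2S)-4-methyl-5-oxo-2,5-dihydrofuran-2-yl]-2-(prop-1-en-2-yl)butanal (C6 aldehyde)
Conditions: Dess–Martin periodinane, NaHCO3, CH2Cl2, 0 °C; used at once
Reagents that add atoms: none
Why: Buffered Dess–Martin oxidation gives the C6 aldehyde without acid or base, so that C5, which is α to the new carbonyl and allylic, should neither epimerise nor let the isopropenyl double bond move into conjugation before the aldehyde is used in step 14.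

Step 14
Reactants: 23 (2S,3S,4S)-4-[(tert-butyldimethylsilyl)oxy]-3-ethenyl-3-methyl-4-[(2S)-4-methyl-5-oxo-2,5-dihydrofuran-2-yl]-2-(prop-1-en-2-yl)butanal
Product: 24 9α-[(tert-butyldimethylsilyl)oxy]-6α-hydroxyelema-1,3-dien-12,8β-olide (7αH,8αH cis-fused; C11 epimers)
Conditions: SmI2 (0.1 M in THF, 2.5 equiv), t-BuOH (2 equiv), THF, −78 → 0 °C
Reagents that add atoms: none
Why: SmI2 ketyl–olefin cyclisation in the 6-exo-trig mode, in which the C6 ketyl radical adds to the butenolide β-carbon C7 and closes the cyclohexane; since the tether hangs from C8 the new bond can only form on the lactone face that carries C9, which fixes C7 and the cis ring fusion (H7 and H8 syn), whereas the C6 carbinol (ketyl oxygen expected to turn away from the lactone, 6α) and the protonated C11 are not relied on and are set in steps 16 and 17.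

Step 15
Reactants: 24 9α-[(tert-butyldimethylsilyl)oxy]-6α-hydroxyelema-1,3-dien-12,8β-olide
Product: 25 9α-[(tert-butyldimethylsilyl)oxy]-6-oxoelema-1,3-dien-12,8β-olide (C11 epimers)
Conditions: Dess–Martin periodinane, NaHCO3, CH2Cl2, 0 → 20 °C
Reagents that add atoms: none
Why: Dess–Martin oxidation turns either C6 epimer into the same ketone under buffered neutral conditions, chosen because base could enolise C7 and expel the β-acyloxy oxygen at C8.

Step 16
Reactants: 25 9α-[(tert-butyldimethylsilyl)oxy]-6-oxoelema-1,3-dien-12,8β-olide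
Product: 26 9α-[(tert-butyldimethylsilyl)oxy]-6β-hydroxyelema-1,3-dien-12,8β-olide (C11 epimers)
Conditions: NaBH4, CeCl3·7H2O, MeOH–THF, −78 °C; AcOH quench
Reagents that add atoms: none
Why: Luche reduction under steric approach control: in the chair that keeps the C5 and C7 substituents equatorial the β-face of the C6 carbonyl is screened by the syn-axial C14 methyl group and the C8 oxygen, so hydride should arrive from the α-face and give the 6β-alcohol, while the cold, weakly basic cerium medium disfavours enolisation and lactone migration.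

Step 17
Reactants: 26 9α-[(tert-butyldimethylsilyl)oxy]-6β-hydroxyelema-1,3-dien-12,8β-olide; 27 isobutyric anhydride
Product: 29 (11R)-9α-[(tert-butyldimethylsilyl)oxy]-6β-(isobutyryloxy)elema-1,3-dien-12,8β-olide, via C11-epimeric isobutyrates 28 (not isolated)
Conditions: (i-PrCO)2O, 4-(dimethylamino)pyridine, Et3N, toluene, 40 °C; then DBU, 80 °C
Reagents that add atoms: isobutyric anhydride, CC(C)C(=O)OC(=O)C(C)C
Why: Acylation catalysed by 4-(dimethylamino)pyridine esterifies the hindered 6β-hydroxyl, and DBU then equilibrates the lactone α-carbon C11 through its enolate to the more stable epimer with the C13 methyl on the convex face of the cis-fused lactone, trans to the C7–C6 bond, which is the configuration of the target.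

Step 18
Reactants: 29 (11R)-9α-[(tert-butyldimethylsilyl)oxy]-6β-(isobutyryloxy)elema-1,3-dien-12,8β-olide
Product: 30 (11R)-9α-hydroxy-6β-(isobutyryloxy)elema-1,3-dien-12,8β-olide
Conditions: HF (48% aq), MeCN, 20 °C
Reagents that add atoms: none
Why: Fluoride-mediated desilylation with aqueous HF removes the hindered secondary silyl ether at C9 under acidic conditions that leave the isobutyrate, the lactone and the alkenes alone and give no alkoxide that could shift an acyl group.

Step 19
Reactants: 30 (11R)-9α-hydroxy-6β-(isobutyryloxy)elema-1,3-dien-12,8β-olide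
Product: 32 CNP0198892.2 (9α-hydroxy-6β-isobutyryloxy-15-oxoelema-1,3-dien-12,8β-olide), via allylic alcohol 31 (not isolated)
Conditions: SeO2 (0.5 equiv), t-BuOOH, CH2Cl2, 20 °C; filtration; then MnO2, CH2Cl2, 20 °C
Reagents that add atoms: selenium dioxide, O=[Se]=O; tert-butyl hydroperoxide, CC(C)(C)OO
Why: Selenium dioxide allylic oxidation (ene reaction followed by [2,3]-sigmatropic shift) can only strike the isopropenyl group, the C10 vinyl group having no allylic hydrogen, and prefers its methyl group to the C5 methine, and MnO2 then oxidises the resulting primary allylic alcohol 31, but not the non-allylic C9 hydroxyl, to the 2-substituted acrolein of the target.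

Compound list
1 | furfural (furan-2-carbaldehyde) | O=Cc1ccco1 | starting material
2 | furfural endoperoxide, 2,3,7-trioxabicyclo[2.2.1]hept-5-ene-1-carbaldehyde (formed in the flask) | O=CC12OOC(C=C1)O2 | intermediate
3 | 5-hydroxyfuran-2(5H)-one, racemic | OC1OC(=O)C=C1 | intermediate
4 | (+)-menthol, (1S,2R,5S)-2-isopropyl-5-methylcyclohexan-1-ol | C[C@H]1CC[C@@H]([C@H](C1)O)C(C)C | starting material
5 | (5R)-5-[(1S,2R,5S)-menthyloxy]furan-2(5H)-one (soluble epimer, equilibrated in the flask) | C[C@H]1CC[C@@H]([C@H](C1)O[C@@H]2OC(=O)C=C2)C(C)C | intermediate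
6 | (5S)-5-[(1S,2R,5S)-menthyloxy]furan-2(5H)-one | C[C@H]1CC[C@@H]([C@H](C1)O[C@H]2OC(=O)C=C2)C(C)C | intermediate
7 | isopropenylmagnesium bromide (solution in THF) | C=C(C)[Mg]Br | starting material
8 | iodomethane | CI | starting material
9 | bromomagnesium enolate of (4R,5S)-5-menthyloxy-4-(prop-1-en-2-yl)dihydrofuran-2(3H)-one (formed in the flask) | C[C@H]1CC[C@@H]([C@H](C1)O[C@H]2OC(O[Mg]Br)=C[C@@H]2C(C)=C)C(C)C | intermediate
10 | (3S,4R,5S)-3-methyl-5-[(1S,2R,5S)-menthyloxy]-4-(prop-1-en-2-yl)dihydrofuran-2(3H)-one, 3,4-trans and 4,5-trans | C[C@H]1CC[C@@H]([C@H](C1)O[C@H]2OC(=O)[C@@H](C)[C@@H]2C(C)=C)C(C)C | intermediate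
11 | acetaldehyde | CC=O | starting material
12 | lithium enolate of 10 (formed in the flask) | C[C@H]1CC[C@@H]([C@H](C1)O[C@H]2OC(O[Li])=C(C)[C@@H]2C(C)=C)C(C)C | intermediate
13 | (3R,4S,5S)-3-(1-hydroxyethyl)-3-methyl-5-[(1S,2R,5S)-menthyloxy]-4-(prop-1-en-2-yl)dihydrofuran-2(3H)-one, hydroxyethyl trans and methyl cis to isopropenyl, both carbinol epimers | C[C@H]1CC[C@@H]([C@H](C1)O[C@H]2OC(=O)[C@@](C)(C(C)O)[C@@H]2C(C)=C)C(C)C | intermediate
14 | (3S,4S,5S)-3-ethenyl-3-methyl-5-[(1S,2R,5S)-menthyloxy]-4-(prop-1-en-2-yl)dihydrofuran-2(3H)-one, vinyl trans to isopropenyl | C[C@H]1CC[C@@H]([C@H](C1)O[C@H]2OC(=O)[C@@](C)(C=C)[C@@H]2C(C)=C)C(C)C | intermediate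
15 | (2S,3S)-2-ethenyl-2-methyl-3-(prop-1-en-2-yl)butane-1,4-diol (C9–OH at C1, C6–OH at C4) | OC[C@@](C)(C=C)[C@@H](CO)C(C)=C | intermediate
16 | (2S,3S)-4-[(tert-butyldimethylsilyl)oxy]-2-ethenyl-2-methyl-3-(prop-1-en-2-yl)butan-1-ol | OC[C@@](C)(C=C)[C@@H](CO[Si](C)(C)C(C)(C)C)C(C)=C | intermediate
17 | (2S,3S)-4-[(tert-butyldimethylsilyl)oxy]-2-ethenyl-2-methyl-3-(prop-1-en-2-yl)butanal | O=C[C@@](C)(C=C)[C@@H](CO[Si](C)(C)C(C)(C)C)C(C)=C | intermediate
18 | 3-methylfuran-2(5H)-one | CC1=CCOC1=O | starting material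
19 | tert-butyldimethyl[(3-methylfuran-2-yl)oxy]silane | Cc1ccoc1O[Si](C)(C)C(C)(C)C | intermediate
20 | (5S)-5-[(1S,2S,3S)-4-[(tert-butyldimethylsilyl)oxy]-2-ethenyl-1-hydroxy-2-methyl-3-(prop-1-en-2-yl)butyl]-3-methylfuran-2(5H)-one | C=C[C@](C)([C@H](O)[C@H]1OC(=O)C(C)=C1)[C@@H](CO[Si](C)(C)C(C)(C)C)C(C)=C | intermediate
21 | (5S)-5-[(1S,2S,3S)-1,4-bis[(tert-butyldimethylsilyl)oxy]-2-ethenyl-2-methyl-3-(prop-1-en-2-yl)butyl]-3-methylfuran-2(5H)-one | C=C[C@](C)([C@H](O[Si](C)(C)C(C)(C)C)[C@H]1OC(=O)C(C)=C1)[C@@H](CO[Si](C)(C)C(C)(C)C)C(C)=C | intermediate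
22 | (5S)-5-[(1S,2S,3S)-1-[(tert-butyldimethylsilyl)oxy]-2-ethenyl-4-hydroxy-2-methyl-3-(prop-1-en-2-yl)butyl]-3-methylfuran-2(5H)-one | C=C[C@](C)([C@H](O[Si](C)(C)C(C)(C)C)[C@H]1OC(=O)C(C)=C1)[C@@H](CO)C(C)=C | intermediate
23 | (2S,3S,4S)-4-[(tert-butyldimethylsilyl)oxy]-3-ethenyl-3-methyl-4-[(2S)-4-methyl-5-oxo-2,5-dihydrofuran-2-yl]-2-(prop-1-en-2-yl)butanal | C=C[C@](C)([C@H](O[Si](C)(C)C(C)(C)C)[C@H]1OC(=O)C(C)=C1)[C@@H](C=O)C(C)=C | intermediate
24 | 9α-[(tert-butyldimethylsilyl)oxy]-6α-hydroxyelema-1,3-dien-12,8β-olide, 7αH,8αH, C11 unassigned (epimers) | C=C[C@]1(C)[C@H](O[Si](C)(C)C(C)(C)C)[C@H]2OC(=O)C(C)[C@H]2[C@H](O)[C@H]1C(C)=C | intermediate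
25 | 9α-[(tert-butyldimethylsilyl)oxy]-6-oxoelema-1,3-dien-12,8β-olide, C11 epimers | C=C[C@]1(C)[C@H](O[Si](C)(C)C(C)(C)C)[C@H]2OC(=O)C(C)[C@H]2C(=O)[C@H]1C(C)=C | intermediate
26 | 9α-[(tert-butyldimethylsilyl)oxy]-6β-hydroxyelema-1,3-dien-12,8β-olide, C11 epimers | C=C[C@]1(C)[C@H](O[Si](C)(C)C(C)(C)C)[C@H]2OC(=O)C(C)[C@H]2[C@@H](O)[C@H]1C(C)=C | intermediate
27 | isobutyric anhydride | CC(C)C(=O)OC(=O)C(C)C | starting material
28 | 9α-[(tert-butyldimethylsilyl)oxy]-6β-(isobutyryloxy)elema-1,3-dien-12,8β-olide, C11 epimers (formed in the flask) | C=C[C@]1(C)[C@H](O[Si](C)(C)C(C)(C)C)[C@H]2OC(=O)C(C)[C@H]2[C@@H](OC(=O)C(C)C)[C@H]1C(C)=C | intermediate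
29 | (11R)-9α-[(tert-butyldimethylsilyl)oxy]-6β-(isobutyryloxy)elema-1,3-dien-12,8β-olide | C=C[C@]1(C)[C@H](O[Si](C)(C)C(C)(C)C)[C@H]2OC(=O)[C@H](C)[C@H]2[C@@H](OC(=O)C(C)C)[C@H]1C(C)=C | intermediate
30 | (11R)-9α-hydroxy-6β-(isobutyryloxy)elema-1,3-dien-12,8β-olide | C=C[C@]1(C)[C@H](O)[C@H]2OC(=O)[C@H](C)[C@H]2[C@@H](OC(=O)C(C)C)[C@H]1C(C)=C | intermediate
31 | (11R)-9α,15-dihydroxy-6β-(isobutyryloxy)elema-1,3-dien-12,8β-olide (formed in the flask) | C=C[C@]1(C)[C@H](O)[C@H]2OC(=O)[C@H](C)[C@H]2[C@@H](OC(=O)C(C)C)[C@H]1C(=C)CO | intermediate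
32 | CNP0198892.2, (5R,6S,7S,8S,9S,10S,11R)-9-hydroxy-6-(isobutyryloxy)-15-oxoelema-1,3-dien-12,8-olide | C=C[C@]1(C)[C@H](O)[C@H]2OC(=O)[C@H](C)[C@H]2[C@@H](OC(=O)C(C)C)[C@H]1C(=C)C=O | target

Total step count: 19 (18 in the main line and 1 for silyloxyfuran 19).
Longest linear sequence: 18 steps (steps 1–8 and 10–19, from furfural).

Steps most likely to fail

Step 3. The copper–magnesium enolate may alkylate sluggishly, so that the conjugate adduct is simply protonated, or is methylated at oxygen or twice. Face selectivity may also erode if the addition warms. Fallback: the two bonds are made in separate operations. From 6, the same cuprate addition is quenched with NH4Cl at −78 °C to give (4R,5S)-5-[(1S,2R,5S)-menthyloxy]-4-(prop-1-en-2-yl)dihydrofuran-2(3H)-one F1. F1 is then deprotonated with LDA in THF at −78 °C and the lithium enolate is methylated with iodomethane trans to the isopropenyl group, returning to the route at 10.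

Step 10. Facial discrimination at the α-quaternary aldehyde rests on a small size difference between vinyl and methyl, and threo control may be incomplete, so a hard-to-separate diastereomer mixture may result. Fallback: C8 and C9 are set by an auxiliary and the butenolide is built afterwards.
- From 17, an Evans syn-glycolate aldol with (R)-4-benzyl-3-[2-(4-methoxybenzyloxy)acetyl]oxazolidin-2-one (Bu2BOTf, Et3N, CH2Cl2, −78 → 0 °C) gives the syn-aldol imide F2. The (R)-auxiliary is the one whose syn sense matches the C8/C9 configuration of 20.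
- TBSOTf and 2,6-lutidine give the 9-O-silyl imide F3.
- LiBH4 (THF, MeOH, 0 °C) removes the auxiliary and gives the primary C7 alcohol F4.
- Dess–Martin oxidation gives the α-alkoxy C7 aldehyde F5.
- Still–Gennari olefination with methyl 2-[bis(2,2,2-trifluoroethoxy)phosphoryl]propanoate (KN(SiMe3)2, 18-crown-6, THF, −78 °C) gives the (Z)-enoate F6.
- DDQ (CH2Cl2, pH 7 buffer) frees the C8 hydroxyl, which closes onto the Z-ester to form the butenolide, returning to the route at 21.

Step 14. The ketyl may be reduced further to the alcohol or dimerise by pinacol coupling faster than it cyclises, and the aldehyde may lose its C5 configuration or isomerise into conjugation before ring closure. Fallback: from 23, an intramolecular Stetter reaction closes the same C6–C7 bond through the Breslow intermediate, without single-electron steps. Conditions: 2-(pentafluorophenyl)-6,7-dihydro-5H-pyrrolo[2,1-c][1,2,4]triazol-2-ium tetrafluoroborate (20 mol %), i-Pr2NEt, toluene, 40 °C. The tether again enforces the cis fusion, and the C6 ketone is formed directly, returning to the route at 25. No compound outside the list is made (F0).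

Further compounds
F1 | step 3 | (4R,5S)-5-[(1S,2R,5S)-menthyloxy]-4-(prop-1-en-2-yl)dihydrofuran-2(3H)-one | C[C@H]1CC[C@@H]([C@H](C1)O[C@H]2OC(=O)C[C@@H]2C(C)=C)C(C)C
F2 | step 10 | (R)-4-benzyl-3-acyl-oxazolidin-2-one syn-glycolate aldol adduct of 17 (C8–OPMB, C9–OH, C7 imide carbonyl) | C=C[C@](C)([C@H](O)[C@@H](OCc1ccc(OC)cc1)C(=O)N1[C@H](Cc2ccccc2)COC1=O)[C@@H](CO[Si](C)(C)C(C)(C)C)C(C)=C
F3 | step 10 | 9-O-tert-butyldimethylsilyl ether of F2 | C=C[C@](C)([C@H](O[Si](C)(C)C(C)(C)C)[C@@H](OCc1ccc(OC)cc1)C(=O)N1[C@H](Cc2ccccc2)COC1=O)[C@@H](CO[Si](C)(C)C(C)(C)C)C(C)=C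
F4 | step 10 | C7 primary alcohol (6,9-bis-O-silyl, 8-O-PMB triol derivative) | C=C[C@](C)([C@H](O[Si](C)(C)C(C)(C)C)[C@@H](OCc1ccc(OC)cc1)CO)[C@@H](CO[Si](C)(C)C(C)(C)C)C(C)=C
F5 | step 10 | C7 aldehyde (α-PMB-oxy aldehyde) | C=C[C@](C)([C@H](O[Si](C)(C)C(C)(C)C)[C@@H](OCc1ccc(OC)cc1)C=O)[C@@H](CO[Si](C)(C)C(C)(C)C)C(C)=C
F6 | step 10 | methyl (Z)-2-methyl-4-(PMB-oxy)-enoate (C7=C11 Z, C12 methyl ester) | C=C[C@](C)([C@H](O[Si](C)(C)C(C)(C)C)[C@@H](OCc1ccc(OC)cc1)/C=C(/C)C(=O)OC)[C@@H](CO[Si](C)(C)C(C)(C)C)C(C)=C
F0 | step 14 | none | none
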